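**Retrosynthetic overview**

1. Target 24 ⇐ phenol silyl ether 23 ⇐ hydroxyl-directed α-epoxidation of dauc-8-ene 22 ⇐ ring-closing metathesis (C8=C9, seven-membered ring) of cyclopentane diene 20.
2. 20 ⇐ acylation of the tertiary C4 alkoxide of 18 with acid chloride 4 (three steps from vanillin).
3. C6 carbinol of 17 ⇐ aldehyde 15 + chiral methallylborane 9 (three steps from (+)-α-pinene); this union also fixes the absolute configuration.
4. 15 ⇐ diol 14 ⇐ oxasilolane 13 ⇐ silicon-tethered 5-exo radical cyclisation/allyl transfer of 12, made from 3-methylcyclopent-2-enone and i-PrMgCl (stereochemical relay C4 → C5 → C1).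
5. Ring order: cyclopentane (purchased) → temporary oxasilolane → cycloheptene by RCM → oxirane.

Assumption and convention: daucane numbering is used (C1 = C–Me ring-fusion carbon, C4 = C(O)(i-Pr), C5 = ring-fusion CH, C6 = CHOH, C8 = C–Me; β = face of the C1 methyl). No reliable one-step enantioselective route to the tertiary allylic alcohol exists, so 11–15 are racemates, drawn as the antipode that is carried on. Step 11 is the resolving step: the enantiopure borane turns the two antipodes of 15 into two diastereomers, and only 17 is carried on (at most 50 % yield in that step).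

**Step 1**
Reactants: 1 vanillin
Product: 2 4-[(tert-butyldimethylsilyl)oxy]-3-methoxybenzaldehyde
Conditions: TBSCl, imidazole, CH2Cl2, 0 °C → rt
Reagents that add atoms: tert-butyldimethylsilyl chloride, CC(C)(C)[Si](C)(C)Cl
Why: Imidazole-promoted O-silylation masks the phenol so that the later acid chloride and alkoxide chemistry is possible.

**Step 2**
Reactants: 2 4-[(tert-butyldimethylsilyl)oxy]-3-methoxybenzaldehyde
Product: 3 4-[(tert-butyldimethylsilyl)oxy]-3-methoxybenzoic acid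
Conditions: NaClO2, NaH2PO4, 2-methylbut-2-ene, t-BuOH/H2O, rt
Reagents that add atoms: sodium chlorite, [Na+].[O-]Cl=O
Why: Pinnick oxidation converts the aldehyde to the acid under buffered conditions that leave the aryl silyl ether intact.

**Step 3**
Reactants: 3 4-[(tert-butyldimethylsilyl)oxy]-3-methoxybenzoic acid
Product: 4 4-[(tert-butyldimethylsilyl)oxy]-3-methoxybenzoyl chloride
Conditions: (COCl)2, DMF (cat.), CH2Cl2, 0 °C → rt
Reagents that add atoms: oxalyl chloride, O=C(Cl)C(Cl)=O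
Why: Vilsmeier-type activation gives the acid chloride needed to acylate a hindered tertiary alkoxide.

**Step 4**
Reactants: 5 (+)-α-pinene
Product: 6 (−)-diisopinocampheylborane
Conditions: BH3·SMe2, THF, 0 °C, then 0 °C, 72 h with excess 5
Reagents that add atoms: borane–dimethyl sulfide, [BH3-][S+](C)C
Why: Hydroboration occurs anti to the gem-dimethyl bridge and stops at the dialkylborane, and equilibration with excess pinene gives crystalline reagent of ≥99 % ee.

**Step 5**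
Reactants: 6 (−)-diisopinocampheylborane
Product: 7 (−)-B-methoxydiisopinocampheylborane
Conditions: MeOH, Et2O, 0 °C → rt
Reagents that add atoms: methanol, CO
Why: Methanolysis of the B–H bond with loss of H2 gives the storable borinate.

**Step 6**
Reactants: 7 (−)-B-methoxydiisopinocampheylborane
Product: 9 (−)-B-(2-methylallyl)diisopinocampheylborane, via borate complex 8 (not isolated)
Conditions: CH2=C(Me)CH2MgCl, Et2O, −78 °C → rt; pentane, filter Mg salts under Ar
Reagents that add atoms: 2-methylallylmagnesium chloride, CC(=C)C[Mg]Cl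
Why: The Grignard reagent adds to boron and the borate expels MeOMgCl on warming, giving the salt-free Brown methallylborane.

**Step 7**
Reactants: 10 3-methylcyclopent-2-en-1-one
Product: 12 rac-(bromomethyl)dimethyl{[3-methyl-1-(propan-2-yl)cyclopent-2-en-1-yl]oxy}silane, via chloromagnesium alkoxide 11 (not isolated)
Conditions: i-PrMgCl, LaCl3·2LiCl, THF, 0 °C; then BrCH2SiMe2Cl, DMAP (cat.), 0 °C → rt
Reagents that add atoms: isopropylmagnesium chloride, CC(C)[Mg]Cl; (bromomethyl)chlorodimethylsilane, C[Si](C)(Cl)CBr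
Why: Lanthanide-promoted Grignard 1,2-addition to the enone creates the C4 carbinol as a racemate, and the tertiary alkoxide is O-silylated in the same flask to install the radical tether.

**Step 8**
Reactants: 12 rac-(bromomethyl)dimethyl{[3-methyl-1-(propan-2-yl)cyclopent-2-en-1-yl]oxy}silane
Product: 13 rac-(3aR,4R,6aR)-2,2,4-trimethyl-6a-(propan-2-yl)-4-(prop-2-en-1-yl)hexahydro-2H-cyclopenta[d][1,2]oxasilole
Conditions: allylSnBu3 (4 equiv), AIBN (portions), PhH (0.05 M), 80 °C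
Reagents that add atoms: allyltributylstannane, C=CC[Sn](CCCC)(CCCC)CCCC
Why: In this Stork–Nishiyama tethered radical cyclisation the α-silyl radical closes 5-exo onto C5, so C6 must be cis to the C4 oxygen, and Keck allyl transfer to the tertiary C1 radical occurs anti to the new C5 substituent, placing allyl trans and methyl cis to C6.

**Step 9**
Reactants: 13 rac-(3aR,4R,6aR)-2,2,4-trimethyl-6a-(propan-2-yl)-4-(prop-2-en-1-yl)hexahydro-2H-cyclopenta[d][1,2]oxasilole
Product: 14 rac-(1R,2S,3R)-2-(hydroxymethyl)-3-methyl-1-(propan-2-yl)-3-(prop-2-en-1-yl)cyclopentan-1-ol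
Conditions: 30 % H2O2, KF, KHCO3, THF/MeOH, 50 °C
Reagents that add atoms: hydrogen peroxide, OO
Why: Tamao–Fleming oxidation converts C6–Si into C6–OH and frees the tertiary alcohol without touching the terminal alkene or any stereocentre.

**Step 10**
Reactants: 14 rac-(1R,2S,3R)-2-(hydroxymethyl)-3-methyl-1-(propan-2-yl)-3-(prop-2-en-1-yl)cyclopentan-1-ol
Product: 15 rac-(1R,2R,5R)-2-hydroxy-5-methyl-2-(propan-2-yl)-5-(prop-2-en-1-yl)cyclopentane-1-carbaldehyde
Conditions: Dess–Martin periodinane, NaHCO3, CH2Cl2, 0 °C; used crude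
Reagents that add atoms: none
Why: Buffered Dess–Martin oxidation touches only the primary alcohol, and the C5 configuration is also the thermodynamic one (CHO trans to both i-Pr and allyl), so it is not at risk.

**Step 11**
Reactants: 15 rac-(1R,2R,5R)-2-hydroxy-5-methyl-2-(propan-2-yl)-5-(prop-2-en-1-yl)cyclopentane-1-carbaldehyde; 9 (−)-B-(2-methylallyl)diisopinocampheylborane
Product: 17 (1R,2S,3R)-2-[(1S)-1-hydroxy-3-methylbut-3-en-1-yl]-3-methyl-1-(propan-2-yl)-3-(prop-2-en-1-yl)cyclopentan-1-ol, via borinate ester 16 (not isolated)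
Conditions: 9 (2.2 equiv), Et2O, −78 °C; then 3 M NaOH, 30 % H2O2, 0 °C → rt; SiO2 chromatography
Reagents that add atoms: none
Why: Brown methallylboration through a chair Zimmerman–Traxler transition state attacks the aldehyde Si face under reagent control and sets C6 as S in both antipodes of 15, so the racemate becomes two diastereomers, of which 17 has all target configurations and the (1S,2R,3S,1′S) isomer is removed by chromatography.

**Step 12**
Reactants: 17 (1R,2S,3R)-2-[(1S)-1-hydroxy-3-methylbut-3-en-1-yl]-3-methyl-1-(propan-2-yl)-3-(prop-2-en-1-yl)cyclopentan-1-ol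
Product: 18 (1R,2S,3R)-3-methyl-2-{(1S)-3-methyl-1-[(triethylsilyl)oxy]but-3-en-1-yl}-1-(propan-2-yl)-3-(prop-2-en-1-yl)cyclopentan-1-ol
Conditions: TESCl, imidazole, DMAP (cat.), DMF, rt
Reagents that add atoms: chlorotriethylsilane, CC[Si](Cl)(CC)CC
Why: Silylation takes the secondary C6 alcohol and leaves the far more hindered tertiary C4 alcohol free for esterification.

**Step 13**
Reactants: 18 (1R,2S,3R)-3-methyl-2-{(1S)-3-methyl-1-[(triethylsilyl)oxy]but-3-en-1-yl}-1-(propan-2-yl)-3-(prop-2-en-1-yl)cyclopentan-1-ol; 4 4-[(tert-butyldimethylsilyl)oxy]-3-methoxybenzoyl chloride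
Product: 20 (1R,2S,3R)-3-methyl-2-{(1S)-3-methyl-1-[(triethylsilyl)oxy]but-3-en-1-yl}-1-(propan-2-yl)-3-(prop-2-en-1-yl)cyclopentyl 4-[(tert-butyldimethylsilyl)oxy]-3-methoxybenzoate, via lithium alkoxide 19 (not isolated)
Conditions: n-BuLi, THF, −78 °C; then 4, −78 → 0 °C
Reagents that add atoms: none
Why: Acylation of the pre-formed lithium alkoxide by the acid chloride is the standard way to esterify a hindered tertiary alcohol, forms only the O–acyl bond (C4 untouched), and the low temperature suppresses 1,5-silyl migration.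

**Step 14**
Reactants: 20 (1R,2S,3R)-3-methyl-2-{(1S)-3-methyl-1-[(triethylsilyl)oxy]but-3-en-1-yl}-1-(propan-2-yl)-3-(prop-2-en-1-yl)cyclopentyl 4-[(tert-butyldimethylsilyl)oxy]-3-methoxybenzoate
Product: 21 (1R,4R,5S,6S)-6-[(triethylsilyl)oxy]dauc-8-en-4-yl 4-[(tert-butyldimethylsilyl)oxy]-3-methoxybenzoate
Conditions: Grubbs II (5–10 mol %), CH2Cl2 (0.005 M), 40 °C
Reagents that add atoms: none
Why: Ring-closing metathesis between the allyl and the 1,1-disubstituted methallyl alkene closes the trans-fused cycloheptene with the trisubstituted C8=C9 bond and loss of ethene, changing no stereocentre.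

**Step 15**
Reactants: 21 (1R,4R,5S,6S)-6-[(triethylsilyl)oxy]dauc-8-en-4-yl 4-[(tert-butyldimethylsilyl)oxy]-3-methoxybenzoate
Product: 22 (1R,4R,5S,6S)-6-hydroxydauc-8-en-4-yl 4-[(tert-butyldimethylsilyl)oxy]-3-methoxybenzoate
Conditions: CSA (cat.), MeOH/CH2Cl2, 0 °C
Reagents that add atoms: none
Why: Mild acid methanolysis removes the alkyl TES ether while the acid-stable aryl TBS ether, the tertiary ester and the alkene survive.

**Step 16**
Reactants: 22 (1R,4R,5S,6S)-6-hydroxydauc-8-en-4-yl 4-[(tert-butyldimethylsilyl)oxy]-3-methoxybenzoate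
Product: 23 (1R,4R,5S,6S,8R,9S)-8,9-epoxy-6-hydroxydaucan-4-yl 4-[(tert-butyldimethylsilyl)oxy]-3-methoxybenzoate
Conditions: VO(acac)2 (5 mol %), t-BuOOH, CH2Cl2, 0 °C → rt
Reagents that add atoms: tert-butyl hydroperoxide, CC(C)(C)OO
Why: In this vanadium-catalysed hydroxyl-directed epoxidation the homoallylic 6α-OH delivers oxygen to the α face, which is also the face away from the angular β-methyl, setting 8R,9S.

**Step 17**
Reactants: 23 (1R,4R,5S,6S,8R,9S)-8,9-epoxy-6-hydroxydaucan-4-yl 4-[(tert-butyldimethylsilyl)oxy]-3-methoxybenzoate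
Product: 24 (1R,4R,5S,6S,8R,9S)-8,9-epoxy-6-hydroxydaucan-4-yl 4-hydroxy-3-methoxybenzoate (CNP0315707.1)
Conditions: KHF2, MeOH, rt
Reagents that add atoms: none
Why: Bifluoride cleaves only the phenolic silyl ether under near-neutral conditions, so the epoxide, the tertiary ester and the free secondary alcohol are not disturbed.

**Compound list**

1 | vanillin (4-hydroxy-3-methoxybenzaldehyde) | COc1cc(C=O)ccc1O | starting material
2 | 4-[(tert-butyldimethylsilyl)oxy]-3-methoxybenzaldehyde | COc1cc(C=O)ccc1O[Si](C)(C)C(C)(C)C | intermediate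
3 | 4-[(tert-butyldimethylsilyl)oxy]-3-methoxybenzoic acid | COc1cc(C(=O)O)ccc1O[Si](C)(C)C(C)(C)C | intermediate
4 | 4-[(tert-butyldimethylsilyl)oxy]-3-methoxybenzoyl chloride | COc1cc(C(=O)Cl)ccc1O[Si](C)(C)C(C)(C)C | intermediate
5 | (+)-α-pinene, (1R,5R)-2,6,6-trimethylbicyclo[3.1.1]hept-2-ene | CC1=CC[C@@H]2C[C@H]1C2(C)C | starting material
6 | (−)-diisopinocampheylborane, bis[(1R,2S,3R,5R)-2,6,6-trimethylbicyclo[3.1.1]heptan-3-yl]borane | B([C@@H]1C[C@@H]2C[C@H]([C@H]1C)C2(C)C)[C@@H]1C[C@@H]2C[C@H]([C@H]1C)C2(C)C | intermediate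
7 | (−)-B-methoxydiisopinocampheylborane | COB([C@@H]1C[C@@H]2C[C@H]([C@H]1C)C2(C)C)[C@@H]1C[C@@H]2C[C@H]([C@H]1C)C2(C)C | intermediate
8 | chloromagnesium methoxy(2-methylallyl)diisopinocampheylborate (not isolated) | CO[B-](CC(C)=C)([C@@H]1C[C@@H]2C[C@H]([C@H]1C)C2(C)C)[C@@H]1C[C@@H]2C[C@H]([C@H]1C)C2(C)C.[Mg+]Cl | intermediate
9 | (−)-B-(2-methylallyl)diisopinocampheylborane (Ipc groups from (+)-α-pinene) | CC(=C)CB([C@@H]1C[C@@H]2C[C@H]([C@H]1C)C2(C)C)[C@@H]1C[C@@H]2C[C@H]([C@H]1C)C2(C)C | intermediate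
10 | 3-methylcyclopent-2-en-1-one | CC1=CC(=O)CC1 | starting material
11 | chloromagnesium 3-methyl-1-(propan-2-yl)cyclopent-2-en-1-olate (racemic, R antipode drawn; not isolated) | Cl[Mg]O[C@@]1(C(C)C)CCC(C)=C1 | intermediate
12 | rac-(bromomethyl)dimethyl{[3-methyl-1-(propan-2-yl)cyclopent-2-en-1-yl]oxy}silane (R antipode drawn) | BrC[Si](C)(C)O[C@@]1(C(C)C)CCC(C)=C1 | intermediate
13 | rac-(3aR,4R,6aR)-2,2,4-trimethyl-6a-(propan-2-yl)-4-(prop-2-en-1-yl)hexahydro-2H-cyclopenta[d][1,2]oxasilole (cis-fused) | C[Si]2(C)O[C@@]1(C(C)C)CC[C@](C)(CC=C)[C@H]1C2 | intermediate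
14 | rac-(1R,2S,3R)-2-(hydroxymethyl)-3-methyl-1-(propan-2-yl)-3-(prop-2-en-1-yl)cyclopentan-1-ol | O[C@@]1(C(C)C)CC[C@](C)(CC=C)[C@H]1CO | intermediate
15 | rac-(1R,2R,5R)-2-hydroxy-5-methyl-2-(propan-2-yl)-5-(prop-2-en-1-yl)cyclopentane-1-carbaldehyde | O[C@@]1(C(C)C)CC[C@](C)(CC=C)[C@H]1C=O | intermediate
16 | O6-diisopinocampheylborinate of 17 (not isolated) | O[C@@]1(C(C)C)CC[C@](C)(CC=C)[C@H]1[C@@H](OB([C@@H]2C[C@@H]3C[C@H]([C@H]2C)C3(C)C)[C@@H]2C[C@@H]3C[C@H]([C@H]2C)C3(C)C)CC(C)=C | intermediate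
17 | (1R,2S,3R)-2-[(1S)-1-hydroxy-3-methylbut-3-en-1-yl]-3-methyl-1-(propan-2-yl)-3-(prop-2-en-1-yl)cyclopentan-1-ol | O[C@@]1(C(C)C)CC[C@](C)(CC=C)[C@H]1[C@@H](O)CC(C)=C | intermediate
18 | (1R,2S,3R)-3-methyl-2-{(1S)-3-methyl-1-[(triethylsilyl)oxy]but-3-en-1-yl}-1-(propan-2-yl)-3-(prop-2-en-1-yl)cyclopentan-1-ol | O[C@@]1(C(C)C)CC[C@](C)(CC=C)[C@H]1[C@@H](O[Si](CC)(CC)CC)CC(C)=C | intermediate
19 | lithium alkoxide of 18 (not isolated) | [Li]O[C@@]1(C(C)C)CC[C@](C)(CC=C)[C@H]1[C@@H](O[Si](CC)(CC)CC)CC(C)=C | intermediate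
20 | (1R,2S,3R)-3-methyl-2-{(1S)-3-methyl-1-[(triethylsilyl)oxy]but-3-en-1-yl}-1-(propan-2-yl)-3-(prop-2-en-1-yl)cyclopentyl 4-[(tert-butyldimethylsilyl)oxy]-3-methoxybenzoate | COc1cc(C(=O)O[C@@]2(C(C)C)CC[C@](C)(CC=C)[C@H]2[C@@H](O[Si](CC)(CC)CC)CC(C)=C)ccc1O[Si](C)(C)C(C)(C)C | intermediate
21 | (1R,4R,5S,6S)-6-[(triethylsilyl)oxy]dauc-8-en-4-yl 4-[(tert-butyldimethylsilyl)oxy]-3-methoxybenzoate (trans-fused hydroazulene) | COc1cc(C(=O)O[C@@]2(C(C)C)CC[C@]3(C)CC=C(C)C[C@H](O[Si](CC)(CC)CC)[C@H]32)ccc1O[Si](C)(C)C(C)(C)C | intermediate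
22 | (1R,4R,5S,6S)-6-hydroxydauc-8-en-4-yl 4-[(tert-butyldimethylsilyl)oxy]-3-methoxybenzoate | COc1cc(C(=O)O[C@@]2(C(C)C)CC[C@]3(C)CC=C(C)C[C@H](O)[C@H]32)ccc1O[Si](C)(C)C(C)(C)C | intermediate
23 | (1R,4R,5S,6S,8R,9S)-8,9-epoxy-6-hydroxydaucan-4-yl 4-[(tert-butyldimethylsilyl)oxy]-3-methoxybenzoate | COc1cc(C(=O)O[C@@]2(C(C)C)CC[C@]3(C)C[C@@H]4O[C@]4(C)C[C@H](O)[C@H]32)ccc1O[Si](C)(C)C(C)(C)C | intermediate
24 | (1R,4R,5S,6S,8R,9S)-8,9-epoxy-6-hydroxydaucan-4-yl 4-hydroxy-3-methoxybenzoate (CNP0315707.1) | COc1cc(C(=O)O[C@@]2(C(C)C)CC[C@]3(C)C[C@@H]4O[C@]4(C)C[C@H](O)[C@H]32)ccc1O | target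

**Totals**

Total step count: 17.
Longest linear sequence: 11 steps (steps 7–17, from 3-methylcyclopent-2-en-1-one 10), which is below two thirds of 17. The aryl branch (steps 1–3) joins at step 13 and the borane branch (steps 4–6) at step 11.

**Steps most likely to fail, with fallbacks**

Step 8 (allyl transfer to a hindered tertiary radical; competing reduction or allylation before cyclisation). The fallback keeps the tether but traps the cyclised radical with a far more reactive acceptor and builds the allyl group afterwards. It sets out from 12 and comes back at 13. Phenyl vinyl sulfone with slow addition of Bu3SnH/AIBN in benzene at 80 °C gives the Giese adduct rac-(3aR,4R,6aR)-2,2,4-trimethyl-4-[2-(phenylsulfonyl)ethyl]-6a-(propan-2-yl)hexahydro-2H-cyclopenta[d][1,2]oxasilole F1. LDA in THF at −78 °C gives rac-(3aR,4R,6aR)-4-[2-lithio-2-(phenylsulfonyl)ethyl]-2,2,4-trimethyl-6a-(propan-2-yl)hexahydro-2H-cyclopenta[d][1,2]oxasilole F2. Alkylation with Bu3SnCH2I gives the β-stannyl sulfone rac-(3aR,4R,6aR)-2,2,4-trimethyl-4-[2-(phenylsulfonyl)-3-(tributylstannyl)propyl]-6a-(propan-2-yl)hexahydro-2H-cyclopenta[d][1,2]oxasilole F3. This eliminates the tin and sulfonyl groups on warming or on silica gel, without fluoride, so the Si–O and Si–C bonds of the oxasilolane are not put at risk, and the terminal alkene obtained is 13.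

Step 11 (very hindered aldehyde, reagent control on a racemate, separation of the two diastereomers, at most 50 % yield). The fallback makes the series enantiopure before the radical step, so that the methallylboration no longer has to split a racemate. It sets out from 10 and comes back at 12.
- CBS reduction ((R)-Me-CBS, catecholborane, toluene, −78 °C) gives (S)-3-methylcyclopent-2-en-1-ol F4.
- i-Pr2NCOCl/Et3N gives (S)-3-methylcyclopent-2-en-1-yl N,N-diisopropylcarbamate F5.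
- s-BuLi/TMEDA in Et2O at −78 °C gives the configurationally stable (S)-1-lithio-3-methylcyclopent-2-en-1-yl N,N-diisopropylcarbamate F6.
- i-PrB(pin) traps it with retention as lithium {1-[(diisopropylcarbamoyl)oxy]-3-methylcyclopent-2-en-1-yl}(propan-2-yl)(pinacolato)borate F7.
- MgBr2·OEt2/MeOH with warming triggers the 1,2-shift of the isopropyl group with inversion at carbon and gives (S)-4,4,5,5-tetramethyl-2-[3-methyl-1-(propan-2-yl)cyclopent-2-en-1-yl]-1,3,2-dioxaborolane F8.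
- NaOH/H2O2 gives (R)-3-methyl-1-(propan-2-yl)cyclopent-2-en-1-ol F9, with the oxygen on the face it occupied in F4.
- Silylation (BrCH2SiMe2Cl, Et3N, DMAP) comes back to the route at 12, now as the single R enantiomer, so 13–15 are single enantiomers and step 11 gives only 17.

Step 13 (acylation of a tertiary alkoxide flanked by i-Pr and a branched C5 substituent; possible silyl migration). The fallback esterifies earlier, when C5 carries only a CH2O group, and builds C6 afterwards. It sets out from 14 and comes back at 22.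
- TESCl/imidazole gives rac-(1R,2S,3R)-3-methyl-1-(propan-2-yl)-3-(prop-2-en-1-yl)-2-{[(triethylsilyl)oxy]methyl}cyclopentan-1-ol F10.
- n-BuLi (THF, −78 °C) gives lithium rac-(1R,2S,3R)-3-methyl-1-(propan-2-yl)-3-(prop-2-en-1-yl)-2-{[(triethylsilyl)oxy]methyl}cyclopentan-1-olate F11.
- Acid chloride 4 acylates it to rac-(1R,2S,3R)-3-methyl-1-(propan-2-yl)-3-(prop-2-en-1-yl)-2-{[(triethylsilyl)oxy]methyl}cyclopentyl 4-[(tert-butyldimethylsilyl)oxy]-3-methoxybenzoate F12.
- PPTS/MeOH gives rac-(1R,2S,3R)-2-(hydroxymethyl)-3-methyl-1-(propan-2-yl)-3-(prop-2-en-1-yl)cyclopentyl 4-[(tert-butyldimethylsilyl)oxy]-3-methoxybenzoate F13.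
- Buffered Dess–Martin oxidation gives rac-(1R,2R,3R)-2-formyl-3-methyl-1-(propan-2-yl)-3-(prop-2-en-1-yl)cyclopentyl 4-[(tert-butyldimethylsilyl)oxy]-3-methoxybenzoate F14, used cold and crude because a β-acyloxy aldehyde can eliminate.
- Methallylboration with 9 (Et2O, −78 °C) gives the O6-diisopinocampheylborinate of the homoallylic alcohol F15.
- Ethanolamine work-up (no hydroxide, which would attack the aryl silyl ether) and diastereomer separation give (1R,2S,3R)-2-[(1S)-1-hydroxy-3-methylbut-3-en-1-yl]-3-methyl-1-(propan-2-yl)-3-(prop-2-en-1-yl)cyclopentyl 4-[(tert-butyldimethylsilyl)oxy]-3-methoxybenzoate F16.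
- Ring-closing metathesis (Grubbs II, CH2Cl2, 40 °C) of F16 comes back to the route at 22.

**Further compounds**

F1 | step 8 | rac-(3aR,4R,6aR)-2,2,4-trimethyl-4-[2-(phenylsulfonyl)ethyl]-6a-(propan-2-yl)hexahydro-2H-cyclopenta[d][1,2]oxasilole | C[Si]2(C)O[C@@]1(C(C)C)CC[C@](C)(CCS(=O)(=O)c3ccccc3)[C@H]1C2
F2 | step 8 | rac-(3aR,4R,6aR)-4-[2-lithio-2-(phenylsulfonyl)ethyl]-2,2,4-trimethyl-6a-(propan-2-yl)hexahydro-2H-cyclopenta[d][1,2]oxasilole (not isolated) | C[Si]2(C)O[C@@]1(C(C)C)CC[C@](C)(CC([Li])S(=O)(=O)c3ccccc3)[C@H]1C2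
F3 | step 8 | rac-(3aR,4R,6aR)-2,2,4-trimethyl-4-[2-(phenylsulfonyl)-3-(tributylstannyl)propyl]-6a-(propan-2-yl)hexahydro-2H-cyclopenta[d][1,2]oxasilole (epimers at the sulfonyl carbon) | C[Si]2(C)O[C@@]1(C(C)C)CC[C@](C)(CC(C[Sn](CCCC)(CCCC)CCCC)S(=O)(=O)c3ccccc3)[C@H]1C2
F4 | step 11 | (S)-3-methylcyclopent-2-en-1-ol | O[C@H]1CCC(C)=C1
F5 | step 11 | (S)-3-methylcyclopent-2-en-1-yl N,N-diisopropylcarbamate | CC(C)N(C(C)C)C(=O)O[C@H]1CCC(C)=C1
F6 | step 11 | (S)-1-lithio-3-methylcyclopent-2-en-1-yl N,N-diisopropylcarbamate (not isolated) | CC(C)N(C(C)C)C(=O)O[C@@]1([Li])CCC(C)=C1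
F7 | step 11 | lithium {1-[(diisopropylcarbamoyl)oxy]-3-methylcyclopent-2-en-1-yl}(propan-2-yl)(pinacolato)borate (not isolated) | CC(C)N(C(C)C)C(=O)O[C@@]1([B-]2(C(C)C)OC(C)(C)C(C)(C)O2)CCC(C)=C1.[Li+]
F8 | step 11 | (S)-4,4,5,5-tetramethyl-2-[3-methyl-1-(propan-2-yl)cyclopent-2-en-1-yl]-1,3,2-dioxaborolane | CC1(C)OB(OC1(C)C)[C@@]2(C(C)C)CCC(C)=C2
F9 | step 11 | (R)-3-methyl-1-(propan-2-yl)cyclopent-2-en-1-ol | O[C@@]1(C(C)C)CCC(C)=C1
F10 | step 13 | rac-(1R,2S,3R)-3-methyl-1-(propan-2-yl)-3-(prop-2-en-1-yl)-2-{[(triethylsilyl)oxy]methyl}cyclopentan-1-ol | O[C@@]1(C(C)C)CC[C@](C)(CC=C)[C@H]1CO[Si](CC)(CC)CC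
F11 | step 13 | lithium rac-(1R,2S,3R)-3-methyl-1-(propan-2-yl)-3-(prop-2-en-1-yl)-2-{[(triethylsilyl)oxy]methyl}cyclopentan-1-olate (not isolated) | [Li]O[C@@]1(C(C)C)CC[C@](C)(CC=C)[C@H]1CO[Si](CC)(CC)CC
F12 | step 13 | rac-(1R,2S,3R)-3-methyl-1-(propan-2-yl)-3-(prop-2-en-1-yl)-2-{[(triethylsilyl)oxy]methyl}cyclopentyl 4-[(tert-butyldimethylsilyl)oxy]-3-methoxybenzoate | COc1cc(C(=O)O[C@@]2(C(C)C)CC[C@](C)(CC=C)[C@H]2CO[Si](CC)(CC)CC)ccc1O[Si](C)(C)C(C)(C)C
F13 | step 13 | rac-(1R,2S,3R)-2-(hydroxymethyl)-3-methyl-1-(propan-2-yl)-3-(prop-2-en-1-yl)cyclopentyl 4-[(tert-butyldimethylsilyl)oxy]-3-methoxybenzoate | COc1cc(C(=O)O[C@@]2(C(C)C)CC[C@](C)(CC=C)[C@H]2CO)ccc1O[Si](C)(C)C(C)(C)C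
F14 | step 13 | rac-(1R,2R,3R)-2-formyl-3-methyl-1-(propan-2-yl)-3-(prop-2-en-1-yl)cyclopentyl 4-[(tert-butyldimethylsilyl)oxy]-3-methoxybenzoate | COc1cc(C(=O)O[C@@]2(C(C)C)CC[C@](C)(CC=C)[C@H]2C=O)ccc1O[Si](C)(C)C(C)(C)C
F15 | step 13 | O6-diisopinocampheylborinate of F16 (not isolated) | COc1cc(C(=O)O[C@@]2(C(C)C)CC[C@](C)(CC=C)[C@H]2[C@@H](OB([C@@H]3C[C@@H]4C[C@H]([C@H]3C)C4(C)C)[C@@H]3C[C@@H]4C[C@H]([C@H]3C)C4(C)C)CC(C)=C)ccc1O[Si](C)(C)C(C)(C)C
F16 | step 13 | (1R,2S,3R)-2-[(1S)-1-hydroxy-3-methylbut-3-en-1-yl]-3-methyl-1-(propan-2-yl)-3-(prop-2-en-1-yl)cyclopentyl 4-[(tert-butyldimethylsilyl)oxy]-3-methoxybenzoate | COc1cc(C(=O)O[C@@]2(C(C)C)CC[C@](C)(CC=C)[C@H]2[C@@H](O)CC(C)=C)ccc1O[Si](C)(C)C(C)(C)C
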